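**Plan**

1. Eremophilane numbering is used: ring A = C1–C5 and C10, ring B = C5–C10, C14/C15 = methyls on C5/C4, C11–C13 = isopropylidene on C7. The first cut is the C3–O ester bond, giving a (3R,4R,5R)-3-hydroxy dienone with the C9 enol masked and (2Z)-3-methyl-4-angeloyloxybut-2-enoic acid.
2. Enabling feature: the vicinal C8/C9 oxygens of the ring B diosphenol, next to C10 and the methyl-bearing C5/C4, mark C8–C9–C10–C5–C4–C3 as the six carbons of 2-methoxy-4,5-dimethylphenol. Ring A is therefore cut at C2–C3 and C1–C10 (Diels–Alder of the dearomatised phenol with an ethylene equivalent), and ring B at C5–C6 (oxy-Cope) and C7–C11 (aldol with acetone).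
3. Forward: oxidative dearomatisation and [4+2] give a bicyclo[2.2.2]octenone that holds ring A plus a temporary C3–C8 bond. Vinyl (C6, C7) adds to C8, and the anionic oxy-Cope shift cleaves C3–C8 and closes ring B to a cis-decalin. Then follow the isopropylidene, ketal to methoxymethyl (MOM)-protected diosphenol, hydroboration of C3=C4, esterification and deprotection.
4. Stereochemistry: C5 comes from the suprafacial [3,3] shift, relayed from bridgehead C10 (which later becomes sp2). C3 and C4 come from syn hydroboration anti to the axial C5 methyl. The absolute configuration comes from a lipase kinetic resolution of the C3 alcohol.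
5. Side chain: the Z geometry comes from syn carbocupration of a 4-silyloxybut-2-ynoate and the angelate from angelic acid; it is joined to C3–OH last by Yamaguchi esterification.

Key step: step 2

Remark: the target is read as (3R,4R,5R), with 3-O trans to the C4 methyl, the C4 and C5 methyls cis, and both side-chain double bonds Z.
Remark: every compound from the cycloadduct of step 2 to the alcohol of step 11 is a racemate; its name carries rac and its SMILES shows the enantiomer that is carried on.
Remark: in the bicyclic compounds the target atoms are the bridgeheads C3 and C10 and the bridges C4=C5, C2–C1 and C8–C9.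

**Route**

Step 1
Reactants: 1 3,4-dimethylanisole
Product: 4 2-methoxy-4,5-dimethylphenol, via aryllithium 2 (not isolated), via arylboronate 3 (not isolated)
Conditions: n-BuLi, TMEDA, Et2O, 0 °C to rt; B(OMe)3, −78 °C to rt; AcOH, 30% H2O2, 0 °C to rt
Reagents that add atoms: hydrogen peroxide, OO
Why: Directed ortho-metalation of the anisole occurs at the ortho position that is not flanked by a methyl group, and borylation followed by oxidative C–B to C–O conversion gives the guaiacol, with no stereocenter involved.

Step 2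
Reactants: 4 2-methoxy-4,5-dimethylphenol; 5 phenyl vinyl sulfone
Product: 7 rac-(1R,4S,7S)-3,3-dimethoxy-5,6-dimethyl-7-(phenylsulfonyl)bicyclo[2.2.2]oct-5-en-2-one, via masked o-benzoquinone 6 (not isolated)
Conditions: PhI(OAc)2, MeOH, 5 (4 equiv), slow addition of 4, 50 °C
Reagents that add atoms: methanol, CO
Why: PhI(OAc)2 oxidises phenol 4 by ligand exchange at iodine and loss of PhI, and methanol captures the resulting cation at the methoxy-bearing carbon (future C9) to give the achiral 6,6-dimethoxycyclohexa-2,4-dienone 6, whose diene C3=C4–C5=C10 then adds the C1=C2 unit of sulfone 5 in a concerted, suprafacial [4+2] cycloaddition. The closest known reaction type is the Diels–Alder reaction of masked o-benzoquinones, generated in situ, with monosubstituted alkenes. The step closes the six-membered carbocycle C3–C2–C1–C10–C5–C4 (the future ring A, bridged by C8–C9 to a bicyclo[2.2.2]octene) by forming C2–C3 and C1–C10 at the two diene termini, both bonds on the same face of each partner. The bridgeheads C3 and C10 are set as a cis pair by this suprafacial addition to a planar, achiral diene, so 7 is racemic, and the sulfonyl-bearing carbon is set endo by the usual secondary-orbital preference but is erased in step 4. The step needs cross-cycloaddition to outrun self-dimerisation of 6, and ortho rather than para capture by methanol; the first is secured by slow generation of 6 in excess 5 and by the methyl group on the C5=C10 bond that would act as dienophile in the dimerisation, the second by the methoxy group that stabilises the cation at C9. It also installs, as the C3–C8 bond, the temporary link that the oxy-Cope step later cleaves.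

Step 3
Reactants: 7 rac-(1R,4S,7S)-3,3-dimethoxy-5,6-dimethyl-7-(phenylsulfonyl)bicyclo[2.2.2]oct-5-en-2-one
Product: 8 rac-(1R,2R,4S,7S)-2-ethenyl-3,3-dimethoxy-5,6-dimethyl-7-(phenylsulfonyl)bicyclo[2.2.2]oct-5-en-2-ol
Conditions: CH2=CHMgBr, THF, −78 to 0 °C; aq. NH4Cl
Reagents that add atoms: vinylmagnesium bromide, C=C[Mg]Br
Why: Grignard 1,2-addition to the bicyclic ketone takes place from the face next to the C4=C5 etheno bridge, which carries no inward hydrogens, and not from the ethano bridge side, so that the vinyl group at the new stereocenter C8 ends syn to C4=C5 as the oxy-Cope step requires.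

Step 4
Reactants: 8 rac-(1R,2R,4S,7S)-2-ethenyl-3,3-dimethoxy-5,6-dimethyl-7-(phenylsulfonyl)bicyclo[2.2.2]oct-5-en-2-ol
Product: 9 rac-(1R,2R,4S)-2-ethenyl-3,3-dimethoxy-5,6-dimethylbicyclo[2.2.2]oct-5-en-2-ol
Conditions: Na/Hg (6% Na), Na2HPO4, MeOH–THF, −20 °C to rt
Reagents that add atoms: none
Why: Reductive desulfonylation with sodium amalgam (electron transfer, loss of sulfinate, protonation) removes the activating group of the ethylene equivalent so that C1 and C2 become the methylene groups of the target and all regio- and endo/exo isomers of step 2 converge, while no stereocenter of the carbinol is touched and, at the carbinol stage, no ketone is present that could stabilise a rearranged homoallyl radical.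

Step 5
Reactants: 9 rac-(1R,2R,4S)-2-ethenyl-3,3-dimethoxy-5,6-dimethylbicyclo[2.2.2]oct-5-en-2-ol
Product: 11 rac-(4aS,8aS)-1,1-dimethoxy-4a,5-dimethyl-3,4,4a,7,8,8a-hexahydronaphthalen-2(1H)-one, via potassium enolate 10 (not isolated)
Conditions: KH, 18-crown-6, THF, 0 °C to rt; aq. NH4Cl
Reagents that add atoms: none
Why: Anionic oxy-Cope rearrangement of the potassium alkoxide through the boat-like transition state enforced by the bicycle forms C5–C6 on the face of C4=C5 that faces the C8–C9 bridge and cleaves the temporary C3–C8 bond, so that the quaternary C5 is set by suprafacial transfer from bridgehead C10 (methyl on C5 cis to H on C10, cis-fused decalin) and the enolate is protonated to the C8 ketone.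

Step 6
Reactants: 11 rac-(4aS,8aS)-1,1-dimethoxy-4a,5-dimethyl-3,4,4a,7,8,8a-hexahydronaphthalen-2(1H)-one
Product: 13 rac-(5S,10S)-11-hydroxy-9,9-dimethoxyeremophil-3-en-8-one, via lithium enolate 12 (not isolated)
Conditions: LiN(iPr)2, THF, −78 °C; acetone, −78 °C; AcOH, −78 °C
Reagents that add atoms: acetone, CC(C)=O
Why: Because C9 is a ketal, LiN(iPr)2 can only form the C7 enolate, which undergoes aldol addition to acetone at low temperature, and the new C7 stereocenter is of no consequence since it becomes sp2 in step 7.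

Step 7
Reactants: 13 rac-(5S,10S)-11-hydroxy-9,9-dimethoxyeremophil-3-en-8-one
Product: 15 rac-(5S,10S)-9,9-dimethoxyeremophila-3,7(11)-dien-8-one, via mesylate 14 (not isolated)
Conditions: MsCl, Et3N, CH2Cl2, 0 °C; DBU, rt
Reagents that add atoms: none
Why: Mesylation of the tertiary alcohol and base-induced E1cB elimination through the C7 enolate give the conjugated tetrasubstituted isopropylidene ketone, which removes the C7 stereocenter.

Step 8
Reactants: 15 rac-(5S,10S)-9,9-dimethoxyeremophila-3,7(11)-dien-8-one
Product: 17 rac-(5R)-9-hydroxyeremophila-3,7(11),9-trien-8-one, via diketone 16 (not isolated)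
Conditions: 2 M aq. HCl, THF, 45 °C
Reagents that add atoms: water, O
Why: Acid hydrolysis of the α-keto ketal gives the 8,9-diketone, whose only enolisable hydrogen sits on C10, so that it tautomerises to the conjugated diosphenol and makes C10 planar, leaving C5 as the only stereocenter.

Step 9
Reactants: 17 rac-(5R)-9-hydroxyeremophila-3,7(11),9-trien-8-one
Product: 18 rac-(5R)-9-(methoxymethoxy)eremophila-3,7(11),9-trien-8-one
Conditions: MOMCl, iPr2NEt, CH2Cl2, 0 °C to rt
Reagents that add atoms: chloromethyl methyl ether, COCCl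
Why: O-Alkylation of the acidic enol with chloromethyl methyl ether under amine base (Williamson-type acetal formation) masks the diosphenol as a base-stable acetal for the borane, enzyme and acylation steps.

Step 10
Reactants: 18 rac-(5R)-9-(methoxymethoxy)eremophila-3,7(11),9-trien-8-one
Product: 20 rac-(3R,4R,5R)-9-(methoxymethoxy)eremophila-7(11),9-diene-3,8-diol, via bis-borane 19 (not isolated)
Conditions: 9-BBN (3 equiv), THF, 0 to 65 °C; NaOH, 30% H2O2, 0 °C
Reagents that add atoms: hydrogen peroxide, OO
Why: 9-BBN first reduces the dienone carbonyl in the 1,2 sense and then hydroborates only the trisubstituted C3=C4 bond, boron going to the less substituted C3 and hydrogen to C4 in a syn addition on the face opposite the axial angular C5 methyl (as with ring A olefins next to the angular methyl of steroids), so that oxidation with retention sets 3-OH trans to the C4 methyl and the C4 methyl cis to the C5 methyl.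

Step 11
Reactants: 20 rac-(3R,4R,5R)-9-(methoxymethoxy)eremophila-7(11),9-diene-3,8-diol
Product: 21 rac-(3R,4R,5R)-3-hydroxy-9-(methoxymethoxy)eremophila-7(11),9-dien-8-one
Conditions: MnO2, CH2Cl2, rt
Reagents that add atoms: none
Why: MnO2 oxidises only the doubly allylic C8 alcohol back to the dienone and leaves the saturated C3 carbinol untouched (chemoselective allylic oxidation).

Step 12
Reactants: 21 rac-(3R,4R,5R)-3-hydroxy-9-(methoxymethoxy)eremophila-7(11),9-dien-8-one
Product: 22 (3R,4R,5R)-9-(methoxymethoxy)-8-oxoeremophila-7(11),9-dien-3-yl acetate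
Conditions: Burkholderia cepacia lipase, vinyl acetate, MTBE, 35 °C, to about half conversion
Reagents that add atoms: vinyl acetate, C=COC(C)=O
Why: Lipase-catalysed kinetic resolution by transesterification should acylate the (3R)-enantiomer faster, as with the fast-reacting enantiomer of menthol and other trans-2-alkylcyclohexanols (large substituent C4, medium substituent C2), which fixes the absolute configuration of C3, C4 and C5 in the acetate while the (3S,4S,5S)-alcohol stays behind and is separated.

Step 13
Reactants: 22 (3R,4R,5R)-9-(methoxymethoxy)-8-oxoeremophila-7(11),9-dien-3-yl acetate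
Product: 23 (3R,4R,5R)-3-hydroxy-9-(methoxymethoxy)eremophila-7(11),9-dien-8-one
Conditions: K2CO3, MeOH, rt
Reagents that add atoms: none
Why: Base-catalysed transesterification with methanol releases the enantiopure alcohol without touching the acetal-protected dienone or any stereocenter.

Step 14
Reactants: 24 tert-butyldimethyl(prop-2-yn-1-yloxy)silane
Product: 26 tert-butyl 4-[(tert-butyldimethylsilyl)oxy]but-2-ynoate, via lithium acetylide 25 (not isolated)
Conditions: n-BuLi, THF, −78 °C; Boc2O, −78 °C to rt; aq. NH4Cl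
Reagents that add atoms: di-tert-butyl dicarbonate, CC(C)(C)OC(=O)OC(=O)OC(C)(C)C
Why: Deprotonation of the terminal alkyne and C-acylation of the acetylide with Boc2O give the tert-butyl ynoate directly.

Step 15
Reactants: 26 tert-butyl 4-[(tert-butyldimethylsilyl)oxy]but-2-ynoate
Product: 27 tert-butyl (2Z)-4-[(tert-butyldimethylsilyl)oxy]-3-methylbut-2-enoate
Conditions: Me2CuLi (from MeLi and CuI), THF, −78 °C; aq. NH4Cl at −78 °C
Reagents that add atoms: lithium dimethylcuprate, [Li+].C[Cu-]C
Why: Syn carbocupration of the ynoate by the Gilman reagent at −78 °C and protonation of the vinylcopper intermediate with retention place the new methyl and the hydrogen cis, which makes the silyloxymethyl group cis to the ester (2Z).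

Step 16
Reactants: 27 tert-butyl (2Z)-4-[(tert-butyldimethylsilyl)oxy]-3-methylbut-2-enoate
Product: 28 tert-butyl (2Z)-4-hydroxy-3-methylbut-2-enoate
Conditions: HF·pyridine, pyridine, THF, 0 °C
Reagents that add atoms: none
Why: Fluoride cleavage of the silyl ether under buffered, weakly acidic conditions frees the primary allylic alcohol, and the bulky tert-butyl ester together with low temperature and immediate use should hold back lactonisation of the Z-configured γ-hydroxy ester.

Step 17
Reactants: 28 tert-butyl (2Z)-4-hydroxy-3-methylbut-2-enoate; 29 angelic acid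
Product: 31 tert-butyl (2Z)-3-methyl-4-{[(2Z)-2-methylbut-2-enoyl]oxy}but-2-enoate, via mixed anhydride 30 (not isolated)
Conditions: 29, 2,4,6-trichlorobenzoyl chloride, Et3N, toluene, rt; then 28, DMAP (cat.), 0 °C to rt
Reagents that add atoms: none
Why: Yamaguchi esterification through the mixed anhydride acylates the primary allylic alcohol under mild conditions that should not isomerise the angelate to the tiglate.

Step 18
Reactants: 31 tert-butyl (2Z)-3-methyl-4-{[(2Z)-2-methylbut-2-enoyl]oxy}but-2-enoate
Product: 32 (2Z)-3-methyl-4-{[(2Z)-2-methylbut-2-enoyl]oxy}but-2-enoic acid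
Conditions: TFA, CH2Cl2, 0 °C to rt
Reagents that add atoms: none
Why: Acidolysis of the tert-butyl ester (loss of isobutene) frees the carboxylic acid while the allylic angelate and both Z double bonds are inert to trifluoroacetic acid at low temperature.

Step 19
Reactants: 23 (3R,4R,5R)-3-hydroxy-9-(methoxymethoxy)eremophila-7(11),9-dien-8-one; 32 (2Z)-3-methyl-4-{[(2Z)-2-methylbut-2-enoyl]oxy}but-2-enoic acid
Product: 34 (3R,4R,5R)-9-(methoxymethoxy)-8-oxoeremophila-7(11),9-dien-3-yl (2Z)-3-methyl-4-{[(2Z)-2-methylbut-2-enoyl]oxy}but-2-enoate, via mixed anhydride 33 (not isolated)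
Conditions: 32, 2,4,6-trichlorobenzoyl chloride, Et3N, toluene, rt; then 23, DMAP, rt
Reagents that add atoms: none
Why: Yamaguchi esterification of the hindered equatorial C3 alcohol with the mixed anhydride of the side-chain acid forms the C3–O ester bond with retention at C3, the only free hydroxyl group being that at C3.

Step 20
Reactants: 34 (3R,4R,5R)-9-(methoxymethoxy)-8-oxoeremophila-7(11),9-dien-3-yl (2Z)-3-methyl-4-{[(2Z)-2-methylbut-2-enoyl]oxy}but-2-enoate
Product: 35 (3R,4R,5R)-9-hydroxy-8-oxoeremophila-7(11),9-dien-3-yl (2Z)-3-methyl-4-{[(2Z)-2-methylbut-2-enoyl]oxy}but-2-enoate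
Conditions: TFA, CH2Cl2–H2O (20:1), 0 °C
Reagents that add atoms: none
Why: Mild acid cleaves the methoxymethyl acetal at its O–CH2–O unit and frees the diosphenol without affecting the esters, the olefin geometries or the stereocenters.

**Compound list**

1 | 3,4-dimethylanisole | COc1ccc(C)c(C)c1 | starting material
2 | (2-methoxy-4,5-dimethylphenyl)lithium, formed in situ | COc1cc(C)c(C)cc1[Li] | intermediate
3 | dimethyl (2-methoxy-4,5-dimethylphenyl)boronate, formed in situ | COc1cc(C)c(C)cc1B(OC)OC | intermediate
4 | 2-methoxy-4,5-dimethylphenol | COc1cc(C)c(C)cc1O | intermediate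
5 | phenyl vinyl sulfone | C=CS(=O)(=O)c1ccccc1 | starting material
6 | 6,6-dimethoxy-3,4-dimethylcyclohexa-2,4-dien-1-one (masked o-benzoquinone), formed in situ | COC1(OC)C=C(C)C(C)=CC1=O | intermediate
7 | rac-(1R,4S,7S)-3,3-dimethoxy-5,6-dimethyl-7-(phenylsulfonyl)bicyclo[2.2.2]oct-5-en-2-one (sulfonyl endo, syn to the C5=C6 bridge, on the carbon next to the bridgehead α to C=O) | COC1(OC)C(=O)[C@@H]2[C@@H](S(=O)(=O)c3ccccc3)C[C@H]1C(C)=C2C | intermediate
8 | rac-(1R,2R,4S,7S)-2-ethenyl-3,3-dimethoxy-5,6-dimethyl-7-(phenylsulfonyl)bicyclo[2.2.2]oct-5-en-2-ol (vinyl syn to the C5=C6 bridge) | COC1(OC)[C@@](O)(C=C)[C@@H]2[C@@H](S(=O)(=O)c3ccccc3)C[C@H]1C(C)=C2C | intermediate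
9 | rac-(1R,2R,4S)-2-ethenyl-3,3-dimethoxy-5,6-dimethylbicyclo[2.2.2]oct-5-en-2-ol | COC1(OC)[C@@](O)(C=C)[C@@H]2CC[C@H]1C(C)=C2C | intermediate
10 | potassium enolate of 11 (C7=C8–O−), formed in situ | CC1=CCC[C@@H]2C(OC)(OC)C([O-])=CC[C@]12C.[K+] | intermediate
11 | rac-(4aS,8aS)-1,1-dimethoxy-4a,5-dimethyl-3,4,4a,7,8,8a-hexahydronaphthalen-2(1H)-one (cis-fused; eremophilane numbering: 9,9-dimethoxy-8-oxo, C3=C4, 5S,10S) | CC1=CCC[C@@H]2C(OC)(OC)C(=O)CC[C@]12C | intermediate
12 | lithium enolate of 11 (C7=C8–O−), formed in situ | CC1=CCC[C@@H]2C(OC)(OC)C([O-])=CC[C@]12C.[Li+] | intermediate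
13 | rac-(5S,10S)-11-hydroxy-9,9-dimethoxyeremophil-3-en-8-one (C7 epimers) | CC1=CCC[C@@H]2C(OC)(OC)C(=O)C(C(C)(C)O)C[C@]12C | intermediate
14 | 11-O-methanesulfonate of 13, formed in situ | CC1=CCC[C@@H]2C(OC)(OC)C(=O)C(C(C)(C)OS(C)(=O)=O)C[C@]12C | intermediate
15 | rac-(5S,10S)-9,9-dimethoxyeremophila-3,7(11)-dien-8-one | CC1=CCC[C@@H]2C(OC)(OC)C(=O)C(=C(C)C)C[C@]12C | intermediate
16 | rac-(5S,10S)-eremophila-3,7(11)-diene-8,9-dione, formed in situ | CC1=CCC[C@@H]2C(=O)C(=O)C(=C(C)C)C[C@]12C | intermediate
17 | rac-(5R)-9-hydroxyeremophila-3,7(11),9-trien-8-one | CC1=CCCC2=C(O)C(=O)C(=C(C)C)C[C@]12C | intermediate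
18 | rac-(5R)-9-(methoxymethoxy)eremophila-3,7(11),9-trien-8-one | CC1=CCCC2=C(OCOC)C(=O)C(=C(C)C)C[C@]12C | intermediate
19 | bis-borane: 3α-(9-borabicyclo[3.3.1]nonan-9-yl) and 8-O-(9-borabicyclo[3.3.1]nonan-9-yl) derivative of 20, formed in situ | C1CCC2CCCC1B2[C@@H]3CCC4=C(OCOC)C(OB5C6CCCC5CCC6)C(=C(C)C)C[C@]4(C)[C@H]3C | intermediate
20 | rac-(3R,4R,5R)-9-(methoxymethoxy)eremophila-7(11),9-diene-3,8-diol (C8 epimers) | O[C@@H]1CCC2=C(OCOC)C(O)C(=C(C)C)C[C@]2(C)[C@H]1C | intermediate
21 | rac-(3R,4R,5R)-3-hydroxy-9-(methoxymethoxy)eremophila-7(11),9-dien-8-one | O[C@@H]1CCC2=C(OCOC)C(=O)C(=C(C)C)C[C@]2(C)[C@H]1C | intermediate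
22 | (3R,4R,5R)-9-(methoxymethoxy)-8-oxoeremophila-7(11),9-dien-3-yl acetate | CC(=O)O[C@@H]1CCC2=C(OCOC)C(=O)C(=C(C)C)C[C@]2(C)[C@H]1C | intermediate
23 | (3R,4R,5R)-3-hydroxy-9-(methoxymethoxy)eremophila-7(11),9-dien-8-one, single enantiomer | O[C@@H]1CCC2=C(OCOC)C(=O)C(=C(C)C)C[C@]2(C)[C@H]1C | intermediate
24 | tert-butyldimethyl(prop-2-yn-1-yloxy)silane | C#CCO[Si](C)(C)C(C)(C)C | starting material
25 | lithium acetylide of 24, formed in situ | [Li]C#CCO[Si](C)(C)C(C)(C)C | intermediate
26 | tert-butyl 4-[(tert-butyldimethylsilyl)oxy]but-2-ynoate | CC(C)(C)OC(=O)C#CCO[Si](C)(C)C(C)(C)C | intermediate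
27 | tert-butyl (2Z)-4-[(tert-butyldimethylsilyl)oxy]-3-methylbut-2-enoate | CC(C)(C)[Si](C)(C)OC/C(C)=C\C(=O)OC(C)(C)C | intermediate
28 | tert-butyl (2Z)-4-hydroxy-3-methylbut-2-enoate | OC/C(C)=C\C(=O)OC(C)(C)C | intermediate
29 | angelic acid, (2Z)-2-methylbut-2-enoic acid | C/C=C(/C)C(=O)O | starting material
30 | angelic 2,4,6-trichlorobenzoic anhydride, formed in situ | C/C=C(/C)C(=O)OC(=O)c1c(Cl)cc(Cl)cc1Cl | intermediate
31 | tert-butyl (2Z)-3-methyl-4-{[(2Z)-2-methylbut-2-enoyl]oxy}but-2-enoate | C/C=C(/C)C(=O)OC/C(C)=C\C(=O)OC(C)(C)C | intermediate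
32 | (2Z)-3-methyl-4-{[(2Z)-2-methylbut-2-enoyl]oxy}but-2-enoic acid | C/C=C(/C)C(=O)OC/C(C)=C\C(=O)O | intermediate
33 | mixed anhydride of 32 with 2,4,6-trichlorobenzoic acid, formed in situ | C/C=C(/C)C(=O)OC/C(C)=C\C(=O)OC(=O)c1c(Cl)cc(Cl)cc1Cl | intermediate
34 | (3R,4R,5R)-9-(methoxymethoxy)-8-oxoeremophila-7(11),9-dien-3-yl (2Z)-3-methyl-4-{[(2Z)-2-methylbut-2-enoyl]oxy}but-2-enoate | C/C=C(/C)C(=O)OC/C(C)=C\C(=O)O[C@@H]1CCC2=C(OCOC)C(=O)C(=C(C)C)C[C@]2(C)[C@H]1C | intermediate
35 | (3R,4R,5R)-9-hydroxy-8-oxoeremophila-7(11),9-dien-3-yl (2Z)-3-methyl-4-{[(2Z)-2-methylbut-2-enoyl]oxy}but-2-enoate (CNP0228871.1) | C/C=C(/C)C(=O)OC/C(C)=C\C(=O)O[C@@H]1CCC2=C(O)C(=O)C(=C(C)C)C[C@]2(C)[C@H]1C | target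

**Step count and risks**

Total step count: 20. Longest linear sequence: 15 (steps 1 to 13, then 19 and 20); the side-chain acid is made in 5 steps (14 to 18) and joined in step 19.

Steps most likely to fail, each with one fallback:

Step 2. The risk is that self-dimerisation of the dienone outruns the cycloaddition, because an electron-poor sulfone is a sluggish partner for an electron-poor diene. The fallback sets out from 4: the same dearomatisation is run in the presence of phenyl vinyl sulfide, an electron-rich dienophile that should react with 6 in the inverse-electron-demand sense, to give the sulfide cycloadduct rac-(1R,4S,7S)-3,3-dimethoxy-5,6-dimethyl-7-(phenylsulfanyl)bicyclo[2.2.2]oct-5-en-2-one F1. Sulfur alone is then oxidised with 30% H2O2 and catalytic (NH4)6Mo7O24 in EtOH at 0 °C, which comes back to the route at 7.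

Step 12. The risk is slow or poorly selective enzymatic acylation of the hindered C3 carbinol. The fallback sets out from 21: it is esterified with (S)-2-methoxy-2-phenylacetic acid (DCC, DMAP, CH2Cl2), and the two diastereomeric esters, the (3R,4R,5R)-configured (2S)-2-methoxy-2-phenylacetate F2 and its (3S,4S,5S)-configured diastereomer F3, are separated by chromatography. F2 is cleaved with K2CO3 in MeOH, which comes back to the route at 23.

Step 16. The risk is intramolecular transesterification (lactonisation) of the Z-configured γ-hydroxy ester once the silyl group is off. The fallback sets out from 27: the silyl ether is converted directly into the allylic bromide tert-butyl (2Z)-4-bromo-3-methylbut-2-enoate F4 with Ph3PBr2 (CH2Cl2, 0 °C). F4 is used at once to alkylate the caesium salt of angelic acid 29 (Cs2CO3, DMF, 0 °C to rt). This comes back to the route at 31 without a free hydroxy ester and without an acylation step on the angelate.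

Further compounds
F1 | step 2 | rac-(1R,4S,7S)-3,3-dimethoxy-5,6-dimethyl-7-(phenylsulfanyl)bicyclo[2.2.2]oct-5-en-2-one | COC1(OC)C(=O)[C@@H]2[C@@H](Sc3ccccc3)C[C@H]1C(C)=C2C
F2 | step 12 | (3R,4R,5R)-9-(methoxymethoxy)-8-oxoeremophila-7(11),9-dien-3-yl (2S)-2-methoxy-2-phenylacetate | CO[C@@H](c1ccccc1)C(=O)O[C@@H]1CCC2=C(OCOC)C(=O)C(=C(C)C)C[C@]2(C)[C@H]1C
F3 | step 12 | (3S,4S,5S)-9-(methoxymethoxy)-8-oxoeremophila-7(11),9-dien-3-yl (2S)-2-methoxy-2-phenylacetate | CO[C@@H](c1ccccc1)C(=O)O[C@H]1CCC2=C(OCOC)C(=O)C(=C(C)C)C[C@@]2(C)[C@@H]1C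
F4 | step 16 | tert-butyl (2Z)-4-bromo-3-methylbut-2-enoate | BrC/C(C)=C\C(=O)OC(C)(C)C
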